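The pitfall I had to avoid with the blue run was reading its high early values as something a slower flask could keep, so I first asked what the fall itself allowed.

| setting | blue | south-east | south-west | south |
|---|---|---|---|---|
| substrate | 0.075 M | 0.050 M | 0.050 M | 0.050 M |
| temperature | 75 °C | 75 °C | 35 °C | 55 °C |
| remark | run made earlier |  |  |  |
| time |  | 10 min | 10 min | 10 min |

blue run (percent of the substrate charged)

| time / s | target / % |
|---|---|
| 25.0 | 29.6 |
| 50.0 | 23.9 |
| 80.0 | 20.2 |
| 90.0 | 19.4 |
| 120 | 18.1 |

(readings scatter by 0.3 percentage points)

- a species is counted by the substrate in it: one self-condensation product counts as two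
- the numbers in the tables scatter by 0.3 percentage points (one standard deviation)
- steps under discussion: target <-> isomer of the product B; 2 substrate -> self-condensation product; substrate <-> target; target <-> isomer of the product A
- the earlier runs do not show what temperature does; that part of a forecast is a guess

- which flask leads in amount of target, in percent of the substrate charged ("all alike" within 1.5 percentage points) (south-east / south-west / south / all alike)
- how much target is there at the end, in percent of the substrate charged: south-east
- how much target is there at the end, in percent of the substrate charged: south-west
- how much target is there at the end, in percent of the substrate charged: south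

I took the target to relax at first order towards a plateau c∞, and integrating that one rate gave a closed form:

dc(target)/dt = −λ(c(target) − c∞), so c(target) − c∞ falls as exp(−λt).

In that form, the drops over two equal spans, 50.0 s to 80.0 s and 90.0 s to 120 s, stand in the ratio exp(λ·Δt), where Δt is the shift between the spans, and c∞ cancels. From these readings I got the relaxation rate constant:

λ = 0.0261 s⁻¹, c∞ = 17.0%

Then I turned the question round. For south-east to end a margin of 1.5 percentage points above its plateau, starting from the excess at 25.0 s, λ would have had to be no more than

λc = 0.00370 s⁻¹

The read λ was 7.05 times that, and it gave 15.0 relaxation times, so I put south-east near c∞. For the cooler flasks the blue run showed me no temperature effect, and a leftover excess there also presumed that the target had first been made.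

The forecast named south-west, with 15%, 27% and 18.5% for south-east, south-west and south, below my plateau for south-east and holding that in the cold flask “target is probably still passing slowly through its maximum”.

The simulation put south-east in the lead, with 16.4% against 13.2% in south-west and 12.2% in south.

    target ⇌ isomer of the product B (K = 14.2, k = 0.0374 min⁻¹, Ea = 89.0 kJ mol⁻¹, ΔH = −39.0 kJ mol⁻¹)
    2 substrate → self-condensation product (k = 0.827 L mol⁻¹ min⁻¹, Ea = 49.0 kJ mol⁻¹)
    substrate ⇌ target (K = 0.696, k = 0.0696 min⁻¹, Ea = 97.0 kJ mol⁻¹, ΔH = 14.0 kJ mol⁻¹)
    target ⇌ isomer of the product A (K = 1.20, k = 0.419 min⁻¹, Ea = 84.0 kJ mol⁻¹, ΔH = −23.0 kJ mol⁻¹)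
    (constants at 35 °C)

In south-east, the half-life implied by my λ, 0.443 min, was short against 10 min, and the target stood at 16.4% beside my c∞ of 17.0%, but it was still falling, from 17.7% at 5.00 min through 16.4% at 10.0 min to 6.98% at 100 min, so c∞ was no final level in south-east. South-west, by contrast, still held 37.2% substrate, and its target had risen from 11.3% at 5.00 min to 13.2% at 10.0 min. For the neighbour of south-east charged with 0.20 M, a first-order λ gave the same 15.0 relaxation times and so no excess above its plateau. The simulation gave that neighbour 9.97% target, less than my c∞, beside 52.6% self-condensation product, with target over substrate at 1.35 against 1.32 in south-east.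

The numbers in the tables stem from a simulated flask with made-up constants.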